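The closed, stirred vessel holds electrophile, nucleophile and protic impurity, and the flasks asked about differ in their nucleophile charge.

| setting | spring | dawn | zeta | epsilon | theta |
|---|---|---|---|---|---|
| electrophile | 2 M | 2 M | 2.0 M | 2.0 M | 2.0 M |
| nucleophile | 0.31 equiv | 0.75 equiv | 0.400 equiv | 0.600 equiv | 1.00 equiv |
| protic impurity | 0.20 M | 0.20 M | 0.200 M | 0.200 M | 0.200 M |
| remark | run made earlier | run made earlier |  |  |  |
| time |  |  | 80 min | 80 min | 80 min |

* amount of product at the end, in percent of the electrophile charged for zeta, epsilon, theta, in this order
* the course of these numbers from the first flask to the last (falls all the way / rises all the way / hardly changes / rises, then falls / falls, then rises)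

- candidate steps: nucleophile + acid set free <-> protonated nucleophile; electrophile + nucleophile <-> acid set free + product; nucleophile + protic impurity -> quenched reagent
- "hardly changes" means that all values lie within two and a half points (for a concentration: within two and a half percent of the largest)

| run | time / min | product / % |
|---|---|---|
| spring | 5.00 | 8.9 |
| spring | 15.0 | 13.3 |
| spring | 25.0 | 15.0 |
| spring | 40.0 | 15.7 |
| spring | 60.0 | 16.5 |
| dawn | 12.0 | 30.6 |
| dawn | 25.0 | 35.4 |
| dawn | 30.0 | 35.4 |
| dawn | 50.0 | 36.7 |
| dawn | 60.0 | 37.2 |

(each reading ± 0.5 percentage points)

Read against each other, the tables show early bends and then a slow creep. The spring run stands at 15.0% after 25.0 min and 16.5% after 60.0 min; the dawn run stands at 35.4% and 37.2% at those times. The last spring row lies at about half that run's nucleophile charge, and the last dawn row at about half the dawn charge, each taken as a fraction of the electrophile charged.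

The last dawn row reads 2.02, the nucleophile price: nucleophile charged per product standing late in a run. The last spring row reads 1.88, but the same scatter weighs less on the larger dawn reading, so the dawn value is carried. A price near two fits the candidate steps: each product sets free one acid, which can take a second nucleophile.

My own reckoning divides each charge by that price and gives 19.8%, 29.8% and 49.6%. The forecast, reasoning that “two nucleophile are consumed per product”, gives 21%, 30.3% and 48.5%, and its course reads rises all the way. Its first value is higher than mine and its last lower.

The flasks give 20.4%, 29.8% and 48.3%, and their course reads rises all the way, so the forecast held.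

    nucleophile + acid set free ⇌ protonated nucleophile, settled at all times (K = 350 /M)
    electrophile + nucleophile ⇌ acid set free + product (K = 0.750, k = 0.0440 /M/min)
    nucleophile + protic impurity → quenched reagent (k = 0.0190 /M/min)

The price comes to 1.96 in zeta and 2.07 in theta. In zeta at 80.0 min, the relaxation half-life of the product step alone, both ways together, is 7.07 min, short against the time of 80 min. At that moment, protonated nucleophile, the resting state of the nucleophile, holds 44.1% of zeta's nucleophile charge, more than the 2.3% left free.

Readings and results are simulated for an exercise, and the scatter is random.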